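The numbers in the tables are simulated from invented constants; the scatter is artificial.

At late times the readings of the runs stood still within their scatter: Monday's held near 24.5% of its solid substrate from 5.00 d on. Tuesday's, at 35 °C, colder than any new flask, was flat by 15.0 d, so I took the new flasks to end on plateaus too.

| flask | solid substrate | reagent | temperature | remark | time |
|---|---|---|---|---|---|
| Tuesday's | 0.31 M | 0.46 M | 35 °C | run made earlier |  |
| Monday's | 0.69 M | 0.46 M | 48 °C | run made earlier |  |
| Thursday's | 0.46 M | 0.23 M | 35 °C | run made earlier |  |
| theta | 0.46 M | 0.460 M |  | at 40 °C until 10 d, from then on at 55 °C | 20 d |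
| beta | 0.46 M | 0.460 M | 55 °C |  | 20 d |
| zeta | 0.46 M | 0.460 M | 40 °C |  | 20 d |

| Tuesday's: time / d | Tuesday's: target / % | Monday's: time / d | Monday's: target / % | Thursday's: time / d | Thursday's: target / % |
|---|---|---|---|---|---|
| 5.00 | 43 | 1.67 | 8 | 5.00 | 24 |
| 15.0 | 48 | 5.00 | 25 | 15.0 | 29 |
| 25.0 | 47 | 10.0 | 25 | 25.0 | 27 |
| 40.0 | 46 | 15.0 | 24 | 40.0 | 27 |
| 50.0 | 49 | 20.0 | 24 | 50.0 | 28 |

(scatter of a reading: 1.5 percentage points)

* the flask that comes out highest in amount of target, in percent of the solid substrate charged, or "all alike" when all lie within 1.5 percentage points (theta / beta / zeta / all alike)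
* target at the end, in percent of the solid substrate charged, theta
* target at the end, in percent of the solid substrate charged, beta
* target at the end, in percent of the solid substrate charged, zeta

- solid substrate is a solid; its amount is given per volume of the solution
- the numbers in the tables scatter with a standard deviation of 1.5 percentage points
- at the start none of the solid substrate is in solution
- what has only dissolved of solid substrate counts as not reacted

I folded Monday's plateau and charges together and got 0.367. This is my number, the reagent yield: target at the plateau per reagent charged. Monday's had 0.667 equivalents of reagent, and I took reagent as the limiting reagent there, so the plateau is the reagent yield times [reagent]/[solid substrate]. The new flasks have Monday's [reagent] and equal charges, which gives 36.7% for each.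

Was one number enough? Thursday's, at 0.23 M of reagent and differing from Monday's in [solid substrate] and temperature too, gave 0.555, so the number did not hold from run to run. Tuesday's, with Monday's [reagent] but 1.48 equivalents, gave 0.320, lower, which would mean 32.0% at equal charges. I carried the number across temperature unproven, since Monday's 48 °C lies between 40 °C and 55 °C, and expected the flasks alike.

The forecast parted from me on theta and beta: “The plateaus look like true equilibria”. It gave 26% for theta, 26% for beta and 36% for zeta, and so named zeta as highest.

The flasks gave 38.1% for theta, 37.2% for beta and 38.0% for zeta: all alike.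

    starting material + reagent → target (k = 0.540 M⁻¹ h⁻¹, Ea = 71.0 kJ mol⁻¹)
    starting material + 2 reagent → side product (k = 2.60 M⁻² h⁻¹, Ea = 74.0 kJ mol⁻¹)
    2 starting material → homo dimer (k = 0.240 M⁻¹ h⁻¹, Ea = 72.0 kJ mol⁻¹)
    solid substrate ⇌ starting material, rate k4*(cs4 - [starting material]) while solid is left; crystals form when [starting material] > cs4 (solubility = 0.200 M, k = 0.0190 h⁻¹)
    (constants at 40 °C)

In beta at 2.57 d, the conversion into target used starting material 1.7 times as fast as the conversion into side product, but reagent at 0.85 times that conversion's rate. Beta ended with 0.00948% of its reagent left.

A neighbour flask is beta with 1.2 M of solid substrate, so 0.383 equiv of reagent; the reagent yield gives 14.1% there. It ended at 14.2%.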